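**Plan**

- Retrosynthesis: first the 22 benzyl ethers; then the C4–C8 bond between the middle and lower units; then, in one operation, C3–C4 and O1–C2 of ring C of the middle unit; last the upper C4–aryl bond and the gallate esters.
- Enabling feature: in the middle unit O1 sits on C8a, ortho to C4a, and C4 is benzylic to this phloroglucinol-type ring A. O1–C8a–C4a–C4 can therefore be unmasked from a salicylaldehyde as an o-quinone methide (1-oxadiene), and C2=C3 with its aryl and galloyloxy groups is a (Z)-styryl gallate.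
- Forward: the upper unit from (−)-epicatechin is joined at C4 to 3,5-bis(benzyloxy)phenol and ortho-formylated. A three-component union with HC(OMe)3 and the (Z)-enol gallate builds ring C of the middle unit on it. The lower unit from (+)-catechin is then added at C4, and hydrogenolysis ends the route.
- Stereochemistry: C2/C3 of the upper and lower units come from the chiral pool. Both C4 centres arise by attack anti to the 3-gallate. Middle C2/C3 are cis from the (Z)-alkene geometry, with the absolute sense set by a chiral phosphoramide counter-anion.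

Key step: step 10

Remark: the SMILES is read as epicatechin 3-O-gallate-(4β→8)-epigallocatechin 3-O-gallate-(4β→8)-catechin 3-O-gallate (all C2 R, lower unit 2,3-trans). In step 10 the enantiomer of the catalyst is chosen so that the drawn configuration is formed, and is assumed to be the one matched with the upper unit.

**Step 1**
Reactants: 1 (−)-epicatechin; 2 benzyl bromide
Product: 3 5,7,3',4'-tetra-O-benzyl-(−)-epicatechin
Conditions: BnBr (4.4 equiv), K2CO3 (5 equiv), DMF, 0 °C to rt, argon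
Reagents that add atoms: benzyl bromide, BrCc1ccccc1
Why: Williamson ether synthesis in which K2CO3 ionises only the four phenols, so the C3 alcohol stays free and C2/C3 are untouched.

**Step 2**
Reactants: 3 5,7,3',4'-tetra-O-benzyl-(−)-epicatechin; 4 2-ethoxyethanol
Product: 5 5,7,3',4'-tetra-O-benzyl-4β-(2-ethoxyethoxy)-(−)-epicatechin
Conditions: DDQ (2,3-dichloro-5,6-dicyano-1,4-benzoquinone, 2 equiv), 2-ethoxyethanol (5 equiv), CH2Cl2, rt
Reagents that add atoms: 2-ethoxyethanol, CCOCCO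
Why: DDQ benzylic oxidation (hydride abstraction at C4 to the cation stabilised by ring A) with capture by the alcohol anti to the 3-OH group, which sets C4 as 4β (3,4-trans).

**Step 3**
Reactants: 5 5,7,3',4'-tetra-O-benzyl-4β-(2-ethoxyethoxy)-(−)-epicatechin; 6 3,4,5-tris(benzyloxy)benzoyl chloride
Product: 7 5,7,3',4'-tetra-O-benzyl-4β-(2-ethoxyethoxy)-(−)-epicatechin 3-O-[3,4,5-tris(benzyloxy)benzoate]
Conditions: 6 (1.5 equiv), Et3N (3 equiv), 4-(dimethylamino)pyridine (0.2 equiv), CH2Cl2, 0 °C to rt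
Reagents that add atoms: 3,4,5-tris(benzyloxy)benzoyl chloride, O=C(Cl)c1cc(OCc2ccccc2)c(OCc2ccccc2)c(OCc2ccccc2)c1
Why: acylation of the hindered secondary alcohol by nucleophilic catalysis (acylpyridinium) under basic conditions that leave the acid-labile C4 ether alone.

**Step 4**
Reactants: 7 4β-(2-ethoxyethoxy) gallate of the upper unit; 8 3,5-bis(benzyloxy)phenol
Product: 9 4β-[2-hydroxy-4,6-bis(benzyloxy)phenyl]-5,7,3',4'-tetra-O-benzyl-(−)-epicatechin 3-O-[3,4,5-tris(benzyloxy)benzoate]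
Conditions: 8 (4 equiv), Me3SiOTf (0.2 equiv), CH2Cl2, −78 to −30 °C; then aq. NaHCO3
Reagents that add atoms: 3,5-bis(benzyloxy)phenol, Oc1cc(OCc2ccccc2)cc(OCc2ccccc2)c1
Why: Lewis acid ionisation at C4 and Friedel–Crafts arylation, in which the arene should attack through the carbon ortho to its free OH (less hindered than the carbon between two benzyloxy groups, as C8 against C6 in flavan nucleophiles) and from the β face anti to the participating 3-gallate, setting C4 as 3,4-trans.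

**Step 5**
Reactants: 9 phenol adduct of the upper unit; 10 formaldehyde (as paraformaldehyde)
Product: 12 4β-[3-formyl-2-hydroxy-4,6-bis(benzyloxy)phenyl]-5,7,3',4'-tetra-O-benzyl-(−)-epicatechin 3-O-[3,4,5-tris(benzyloxy)benzoate], via hydroxymethylphenol 11 (not isolated)
Conditions: MgCl2 (2 equiv), Et3N (4 equiv), (CH2O)n (7 equiv), THF, reflux; then 1 M HCl
Reagents that add atoms: formaldehyde, C=O
Why: Casnati–Skattebøl ortho-formylation, in which the magnesium phenoxide delivers formaldehyde to the only free ortho carbon and the benzylic alkoxide is oxidised by a second formaldehyde through hydride transfer.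

**Step 6**
Reactants: 13 (+)-catechin; 2 benzyl bromide
Product: 14 5,7,3',4'-tetra-O-benzyl-(+)-catechin
Conditions: BnBr (4.4 equiv), K2CO3 (5 equiv), DMF, 0 °C to rt, argon
Reagents that add atoms: benzyl bromide, BrCc1ccccc1
Why: Williamson ether synthesis selective for the phenols, as in step 1.

**Step 7**
Reactants: 14 5,7,3',4'-tetra-O-benzyl-(+)-catechin; 6 3,4,5-tris(benzyloxy)benzoyl chloride
Product: 15 5,7,3',4'-tetra-O-benzyl-(+)-catechin 3-O-[3,4,5-tris(benzyloxy)benzoate]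
Conditions: 6 (1.5 equiv), Et3N (3 equiv), 4-(dimethylamino)pyridine (0.2 equiv), CH2Cl2, rt
Reagents that add atoms: 3,4,5-tris(benzyloxy)benzoyl chloride, O=C(Cl)c1cc(OCc2ccccc2)c(OCc2ccccc2)c(OCc2ccccc2)c1
Why: acylation of the equatorial 3-OH by nucleophilic catalysis, with no change at C2/C3.

**Step 8**
Reactants: 16 3,4,5-tris(benzyloxy)benzaldehyde; 17 dimethyl (1-diazo-2-oxopropyl)phosphonate
Product: 18 1,2,3-tris(benzyloxy)-5-ethynylbenzene
Conditions: 17 (1.3 equiv), K2CO3 (2 equiv), MeOH/THF, rt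
Reagents that add atoms: dimethyl (1-diazo-2-oxopropyl)phosphonate, CC(=O)C(=[N+]=[N-])P(=O)(OC)OC
Why: Ohira–Bestmann variant of the Seyferth–Gilbert homologation, in which methanolysis frees the diazomethylphosphonate anion, which olefinates the aldehyde and loses N2 with a 1,2-hydrogen shift to the terminal alkyne.

**Step 9**
Reactants: 18 1,2,3-tris(benzyloxy)-5-ethynylbenzene; 19 3,4,5-tris(benzyloxy)benzoic acid
Product: 20 (Z)-2-[3,4,5-tris(benzyloxy)phenyl]ethenyl 3,4,5-tris(benzyloxy)benzoate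
Conditions: [RuCl2(p-cymene)]2 (2 mol%), P(4-ClC6H4)3 (6 mol%), 4-(dimethylamino)pyridine (8 mol%), toluene, 60 °C
Reagents that add atoms: 3,4,5-tris(benzyloxy)benzoic acid, OC(=O)c1cc(OCc2ccccc2)c(OCc2ccccc2)c(OCc2ccccc2)c1
Why: ruthenium-catalysed anti-Markovnikov addition of a carboxylic acid to a terminal alkyne through a ruthenium vinylidene, whose capture by carboxylate and protonolysis should deliver the (Z)-enol ester.

**Step 10**
Reactants: 12 salicylaldehyde of the upper unit; 20 (Z)-enol gallate; 21 trimethyl orthoformate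
Product: 24 pentadeca-O-benzyl epicatechin 3-O-gallate-(4β→8)-4-methoxy-epigallocatechin 3-O-gallate (middle unit 2R,3R; C4 epimers), via dimethyl acetal 22 (not isolated), via 4-methoxy o-quinone methide 23 (not isolated)
Conditions: 20 (2 equiv), HC(OMe)3 (3 equiv), 3,3'-bis(2,4,6-triisopropylphenyl)-1,1'-binaphthyl-2,2'-diyl N-(trifluoromethylsulfonyl)phosphoramide (10 mol%, of the handedness that delivers the 2R,3R middle unit), 4 Å molecular sieves, toluene/CH2Cl2, −20 °C to rt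
Reagents that add atoms: trimethyl orthoformate, COC(OC)OC; enol ester 20, O=C(O/C=C\c1cc(OCc2ccccc2)c(OCc2ccccc2)c(OCc2ccccc2)c1)c1cc(OCc2ccccc2)c(OCc2ccccc2)c(OCc2ccccc2)c1
Why: Proposed new method: acid turns aldehyde 12 via acetal 22 into the 4-methoxy o-quinone methide 23 (protonated form: an ortho-hydroxyaryl oxocarbenium ion), whose electrophilic C4 is attacked by C3 of enol ester 20 while O1 closes onto C2, an inverse-electron-demand oxa-[4+2] (hetero-Diels–Alder) closure of ring C of the middle unit that makes C3–C4 and O1–C2 together. The closest known reaction types are the acid-catalysed three-component chroman synthesis from salicylaldehydes, orthoformates and styrenes and the chiral Brønsted acid-catalysed [4+2] cycloadditions of o-quinone methides with styrenes; new is the (Z)-β-acyloxystyrene as the 2π partner, which places the oxygen on C3. The regiochemistry needs C3 and not C2 to bond to C4: positive charge at C2 is stabilised by the 4-benzyloxy-substituted aryl group and by closure of the gallate carbonyl to a 2-aryl-1,3-dioxolan-2-ylium ion, whereas attack through C2 would leave a poorly stabilised acyloxycarbenium ion at C3. C2 and C3 should come out cis because both new bonds form on one face of the (Z)-alkene (suprafacial addition; a dioxolanylium ion, if it intervenes, blocks rotation about C2–C3 and is opened by O1 with inversion, which gives the same result). The face of the alkene relative to the upper unit, hence 2R,3R, is to be set by the chiral phosphoramide anion hydrogen-bonded to the phenol and the oxocarbenium ion, and C4 bearing OMe is not controlled because step 11 erases it. Only one oxadiene can form, since ring A carries a single free OH and it is ortho to the formyl group.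

**Step 11**
Reactants: 24 4-methoxy dimer; 15 5,7,3',4'-tetra-O-benzyl-(+)-catechin 3-O-[3,4,5-tris(benzyloxy)benzoate]
Product: 25 docosa-O-benzyl epicatechin 3-O-gallate-(4β→8)-epigallocatechin 3-O-gallate-(4β→8)-catechin 3-O-gallate
Conditions: 15 (4 equiv), Me3SiOTf (0.2 equiv), CH2Cl2, −78 to −30 °C; then aq. NaHCO3
Reagents that add atoms: gallate 15, O=C(O[C@H]1Cc2c(OCc3ccccc3)cc(OCc3ccccc3)cc2O[C@@H]1c1ccc(OCc2ccccc2)c(OCc2ccccc2)c1)c1cc(OCc2ccccc2)c(OCc2ccccc2)c(OCc2ccccc2)c1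
Why: Lewis acid ionisation of either C4 epimer to one cation and Friedel–Crafts attack by C8 of the excess flavan nucleophile from the β face, anti to the 3-gallate (which can shield the α face as a dioxolanylium ion), setting the middle C4 as 3,4-trans.

**Step 12**
Reactants: 25 docosa-O-benzyl trimer
Product: 26 epicatechin 3-O-gallate-(4β→8)-epigallocatechin 3-O-gallate-(4β→8)-catechin 3-O-gallate (target)
Conditions: H2 (1 atm), Pd(OH)2/C, THF/MeOH/H2O (20:1:1), rt; filtration, lyophilisation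
Reagents that add atoms: none
Why: catalytic hydrogenolysis of all 22 benzyl ethers under neutral conditions, which should leave the esters, the flavan C2–O bonds and the interflavan bonds intact.

**Compound list**

1 | (−)-epicatechin (2R,3R) | O[C@@H]1Cc2c(O)cc(O)cc2O[C@@H]1c1ccc(O)c(O)c1 | starting material
2 | benzyl bromide | BrCc1ccccc1 | starting material
3 | 5,7,3',4'-tetra-O-benzyl-(−)-epicatechin | O[C@@H]1Cc2c(OCc3ccccc3)cc(OCc3ccccc3)cc2O[C@@H]1c1ccc(OCc2ccccc2)c(OCc2ccccc2)c1 | intermediate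
4 | 2-ethoxyethanol | CCOCCO | starting material
5 | 5,7,3',4'-tetra-O-benzyl-4β-(2-ethoxyethoxy)-(−)-epicatechin (2,3-cis-3,4-trans) | CCOCCO[C@H]1c2c(OCc3ccccc3)cc(OCc3ccccc3)cc2O[C@H](c2ccc(OCc3ccccc3)c(OCc3ccccc3)c2)[C@@H]1O | intermediate
6 | 3,4,5-tris(benzyloxy)benzoyl chloride | O=C(Cl)c1cc(OCc2ccccc2)c(OCc2ccccc2)c(OCc2ccccc2)c1 | starting material
7 | 5,7,3',4'-tetra-O-benzyl-4β-(2-ethoxyethoxy)-(−)-epicatechin 3-O-[3,4,5-tris(benzyloxy)benzoate] | CCOCCO[C@H]1c2c(OCc3ccccc3)cc(OCc3ccccc3)cc2O[C@H](c2ccc(OCc3ccccc3)c(OCc3ccccc3)c2)[C@@H]1OC(=O)c1cc(OCc2ccccc2)c(OCc2ccccc2)c(OCc2ccccc2)c1 | intermediate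
8 | 3,5-bis(benzyloxy)phenol | Oc1cc(OCc2ccccc2)cc(OCc2ccccc2)c1 | starting material
9 | 4β-[2-hydroxy-4,6-bis(benzyloxy)phenyl]-5,7,3',4'-tetra-O-benzyl-(−)-epicatechin 3-O-[3,4,5-tris(benzyloxy)benzoate] (2,3-cis-3,4-trans) | Oc1cc(OCc2ccccc2)cc(OCc2ccccc2)c1[C@H]1c2c(OCc3ccccc3)cc(OCc3ccccc3)cc2O[C@H](c2ccc(OCc3ccccc3)c(OCc3ccccc3)c2)[C@@H]1OC(=O)c1cc(OCc2ccccc2)c(OCc2ccccc2)c(OCc2ccccc2)c1 | intermediate
10 | formaldehyde (used as paraformaldehyde) | C=O | starting material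
11 | 3-hydroxymethyl derivative of 9 (CH2OH ortho to the free OH; magnesium phenoxide in the flask) | Oc1c(CO)c(OCc2ccccc2)cc(OCc2ccccc2)c1[C@H]1c2c(OCc3ccccc3)cc(OCc3ccccc3)cc2O[C@H](c2ccc(OCc3ccccc3)c(OCc3ccccc3)c2)[C@@H]1OC(=O)c1cc(OCc2ccccc2)c(OCc2ccccc2)c(OCc2ccccc2)c1 | intermediate (not isolated)
12 | 4β-[3-formyl-2-hydroxy-4,6-bis(benzyloxy)phenyl]-5,7,3',4'-tetra-O-benzyl-(−)-epicatechin 3-O-[3,4,5-tris(benzyloxy)benzoate] | Oc1c(C=O)c(OCc2ccccc2)cc(OCc2ccccc2)c1[C@H]1c2c(OCc3ccccc3)cc(OCc3ccccc3)cc2O[C@H](c2ccc(OCc3ccccc3)c(OCc3ccccc3)c2)[C@@H]1OC(=O)c1cc(OCc2ccccc2)c(OCc2ccccc2)c(OCc2ccccc2)c1 | intermediate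
13 | (+)-catechin (2R,3S) | O[C@H]1Cc2c(O)cc(O)cc2O[C@@H]1c1ccc(O)c(O)c1 | starting material
14 | 5,7,3',4'-tetra-O-benzyl-(+)-catechin | O[C@H]1Cc2c(OCc3ccccc3)cc(OCc3ccccc3)cc2O[C@@H]1c1ccc(OCc2ccccc2)c(OCc2ccccc2)c1 | intermediate
15 | 5,7,3',4'-tetra-O-benzyl-(+)-catechin 3-O-[3,4,5-tris(benzyloxy)benzoate] | O=C(O[C@H]1Cc2c(OCc3ccccc3)cc(OCc3ccccc3)cc2O[C@@H]1c1ccc(OCc2ccccc2)c(OCc2ccccc2)c1)c1cc(OCc2ccccc2)c(OCc2ccccc2)c(OCc2ccccc2)c1 | intermediate
16 | 3,4,5-tris(benzyloxy)benzaldehyde | O=Cc1cc(OCc2ccccc2)c(OCc2ccccc2)c(OCc2ccccc2)c1 | starting material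
17 | dimethyl (1-diazo-2-oxopropyl)phosphonate | CC(=O)C(=[N+]=[N-])P(=O)(OC)OC | starting material
18 | 1,2,3-tris(benzyloxy)-5-ethynylbenzene | C#Cc1cc(OCc2ccccc2)c(OCc2ccccc2)c(OCc2ccccc2)c1 | intermediate
19 | 3,4,5-tris(benzyloxy)benzoic acid | OC(=O)c1cc(OCc2ccccc2)c(OCc2ccccc2)c(OCc2ccccc2)c1 | starting material
20 | (Z)-2-[3,4,5-tris(benzyloxy)phenyl]ethenyl 3,4,5-tris(benzyloxy)benzoate | O=C(O/C=C\c1cc(OCc2ccccc2)c(OCc2ccccc2)c(OCc2ccccc2)c1)c1cc(OCc2ccccc2)c(OCc2ccccc2)c(OCc2ccccc2)c1 | intermediate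
21 | trimethyl orthoformate | COC(OC)OC | starting material
22 | dimethyl acetal of 12 | Oc1c(C(OC)OC)c(OCc2ccccc2)cc(OCc2ccccc2)c1[C@H]1c2c(OCc3ccccc3)cc(OCc3ccccc3)cc2O[C@H](c2ccc(OCc3ccccc3)c(OCc3ccccc3)c2)[C@@H]1OC(=O)c1cc(OCc2ccccc2)c(OCc2ccccc2)c(OCc2ccccc2)c1 | intermediate (not isolated)
23 | 4-methoxy o-quinone methide from 22 (6-(methoxymethylidene)cyclohexa-2,4-dienone; exocyclic C=C geometry not defined) | COC=C1C(=O)C([C@H]2c3c(OCc4ccccc4)cc(OCc4ccccc4)cc3O[C@H](c3ccc(OCc4ccccc4)c(OCc4ccccc4)c3)[C@@H]2OC(=O)c2cc(OCc3ccccc3)c(OCc3ccccc3)c(OCc3ccccc3)c2)=C(OCc2ccccc2)C=C1OCc1ccccc1 | intermediate (not isolated)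
24 | pentadeca-O-benzyl epicatechin 3-O-gallate-(4β→8)-4-methoxy-epigallocatechin 3-O-gallate (middle unit 2R,3R, 2,3-cis; C4–OMe as both epimers, erased in step 11) | O=C(O[C@@H]1C(OC)c2c(OCc3ccccc3)cc(OCc3ccccc3)c([C@H]3c4c(OCc5ccccc5)cc(OCc5ccccc5)cc4O[C@H](c4ccc(OCc5ccccc5)c(OCc5ccccc5)c4)[C@@H]3OC(=O)c3cc(OCc4ccccc4)c(OCc4ccccc4)c(OCc4ccccc4)c3)c2O[C@@H]1c1cc(OCc2ccccc2)c(OCc2ccccc2)c(OCc2ccccc2)c1)c1cc(OCc2ccccc2)c(OCc2ccccc2)c(OCc2ccccc2)c1 | intermediate
25 | docosa-O-benzyl epicatechin 3-O-gallate-(4β→8)-epigallocatechin 3-O-gallate-(4β→8)-catechin 3-O-gallate | O=C(O[C@@H]1[C@@H](c2c(OCc3ccccc3)cc(OCc3ccccc3)c3c2O[C@H](c2ccc(OCc4ccccc4)c(OCc4ccccc4)c2)[C@@H](OC(=O)c2cc(OCc4ccccc4)c(OCc4ccccc4)c(OCc4ccccc4)c2)C3)c2c(OCc3ccccc3)cc(OCc3ccccc3)c([C@H]3c4c(OCc5ccccc5)cc(OCc5ccccc5)cc4O[C@H](c4ccc(OCc5ccccc5)c(OCc5ccccc5)c4)[C@@H]3OC(=O)c3cc(OCc4ccccc4)c(OCc4ccccc4)c(OCc4ccccc4)c3)c2O[C@@H]1c1cc(OCc2ccccc2)c(OCc2ccccc2)c(OCc2ccccc2)c1)c1cc(OCc2ccccc2)c(OCc2ccccc2)c(OCc2ccccc2)c1 | intermediate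
26 | epicatechin 3-O-gallate-(4β→8)-epigallocatechin 3-O-gallate-(4β→8)-catechin 3-O-gallate | O=C(O[C@@H]1[C@@H](c2c(O)cc(O)c3c2O[C@H](c2ccc(O)c(O)c2)[C@@H](OC(=O)c2cc(O)c(O)c(O)c2)C3)c2c(O)cc(O)c([C@H]3c4c(O)cc(O)cc4O[C@H](c4ccc(O)c(O)c4)[C@@H]3OC(=O)c3cc(O)c(O)c(O)c3)c2O[C@@H]1c1cc(O)c(O)c(O)c1)c1cc(O)c(O)c(O)c1 | target

**Step count and risks**

Total step count: 12. Longest linear sequence: 8 steps (1, 2, 3, 4, 5, 10, 11, 12).

Steps most likely to fail:

1. Step 10. The alkene may add with reversed regiochemistry if the enol-ester oxygen rather than the aryl group directs it. Facial selectivity may be poor if catalyst and upper unit are mismatched. The cation may also be consumed by Friedel–Crafts attack on ring A of another molecule. The fallback uses known chemistry, sets out from 15 and 7 and comes back at 25. Commercial (−)-epigallocatechin is benzylated (BnBr, K2CO3, DMF) to 5,7,3',4',5'-penta-O-benzyl-(−)-epigallocatechin F1. Oxidation with DDQ in the presence of 2-ethoxyethanol gives the 4β-(2-ethoxyethoxy) derivative F2, and acylation with 6 (Et3N, 4-(dimethylamino)pyridine) gives its 3-O-gallate F3. Me3SiOTf-catalysed condensation of F3 with excess 15 should give the protected epigallocatechin gallate-(4β→8)-catechin gallate dimer F4. A second Me3SiOTf-catalysed condensation of F4, through C8 of its upper unit, with 7 gives 25. Steps 4, 5, 8, 9, 10 and 11 are then not needed.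

2. Step 4. The C4 cation may attack para to the phenol OH (between the two benzyloxy groups) or at oxygen, which would end in a 4→6 linkage. The fallback sets out from 7 and comes back at 12. Me3SiOTf-catalysed condensation of 7 with excess benzene-1,3,5-triol (THF/CH2Cl2), a symmetrical nucleophile without regiochemical choice, should give the 4β-(2,4,6-trihydroxyphenyl) adduct F5. Vilsmeier–Haack formylation (POCl3, DMF, EtOAc, 0 °C, then aq. NaOAc) at one of its two equivalent free positions gives the trihydroxybenzaldehyde F6. Benzylation with 2 equiv of BnBr and K2CO3 should take the OH para to the formyl group and the less hindered chelated OH, and leave free the OH flanked by the formyl and flavanyl groups, which is 12.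

3. Step 11. The dimeric cation may self-condense with ring A positions of another dimer, attack may occur through C6 of 15, and the acid may cleave the existing interflavan bond. The fallback sets out from 24 and comes back at 25. Exchange of OMe for a sulfur leaving group with 2-mercaptobenzothiazole and BF3·OEt2 (CH2Cl2, −78 °C) gives the 4β-(benzothiazol-2-ylthio) dimer F7. AgBF4 (THF, 0 °C) then ionises C4 in the presence of 15 by thiophilic activation, without Brønsted or oxophilic Lewis acid.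

**Further compounds**

F1 | step 10 | 5,7,3',4',5'-penta-O-benzyl-(−)-epigallocatechin | O[C@@H]1Cc2c(OCc3ccccc3)cc(OCc3ccccc3)cc2O[C@@H]1c1cc(OCc2ccccc2)c(OCc2ccccc2)c(OCc2ccccc2)c1
F2 | step 10 | 5,7,3',4',5'-penta-O-benzyl-4β-(2-ethoxyethoxy)-(−)-epigallocatechin | CCOCCO[C@H]1c2c(OCc3ccccc3)cc(OCc3ccccc3)cc2O[C@H](c2cc(OCc3ccccc3)c(OCc3ccccc3)c(OCc3ccccc3)c2)[C@@H]1O
F3 | step 10 | 5,7,3',4',5'-penta-O-benzyl-4β-(2-ethoxyethoxy)-(−)-epigallocatechin 3-O-[3,4,5-tris(benzyloxy)benzoate] | CCOCCO[C@H]1c2c(OCc3ccccc3)cc(OCc3ccccc3)cc2O[C@H](c2cc(OCc3ccccc3)c(OCc3ccccc3)c(OCc3ccccc3)c2)[C@@H]1OC(=O)c1cc(OCc2ccccc2)c(OCc2ccccc2)c(OCc2ccccc2)c1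
F4 | step 10 | pentadeca-O-benzyl epigallocatechin 3-O-gallate-(4β→8)-catechin 3-O-gallate | O=C(O[C@@H]1[C@@H](c2c(OCc3ccccc3)cc(OCc3ccccc3)c3c2O[C@H](c2ccc(OCc4ccccc4)c(OCc4ccccc4)c2)[C@@H](OC(=O)c2cc(OCc4ccccc4)c(OCc4ccccc4)c(OCc4ccccc4)c2)C3)c2c(OCc3ccccc3)cc(OCc3ccccc3)cc2O[C@@H]1c1cc(OCc2ccccc2)c(OCc2ccccc2)c(OCc2ccccc2)c1)c1cc(OCc2ccccc2)c(OCc2ccccc2)c(OCc2ccccc2)c1
F5 | step 4 | 4β-(2,4,6-trihydroxyphenyl)-5,7,3',4'-tetra-O-benzyl-(−)-epicatechin 3-O-[3,4,5-tris(benzyloxy)benzoate] | Oc1cc(O)c(c(O)c1)[C@H]1c2c(OCc3ccccc3)cc(OCc3ccccc3)cc2O[C@H](c2ccc(OCc3ccccc3)c(OCc3ccccc3)c2)[C@@H]1OC(=O)c1cc(OCc2ccccc2)c(OCc2ccccc2)c(OCc2ccccc2)c1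
F6 | step 4 | 4β-(3-formyl-2,4,6-trihydroxyphenyl)-5,7,3',4'-tetra-O-benzyl-(−)-epicatechin 3-O-[3,4,5-tris(benzyloxy)benzoate] | Oc1cc(O)c(C=O)c(O)c1[C@H]1c2c(OCc3ccccc3)cc(OCc3ccccc3)cc2O[C@H](c2ccc(OCc3ccccc3)c(OCc3ccccc3)c2)[C@@H]1OC(=O)c1cc(OCc2ccccc2)c(OCc2ccccc2)c(OCc2ccccc2)c1
F7 | step 11 | pentadeca-O-benzyl epicatechin 3-O-gallate-(4β→8)-4β-(benzothiazol-2-ylthio)-epigallocatechin 3-O-gallate | O=C(O[C@@H]1[C@@H](Sc2nc3ccccc3s2)c2c(OCc3ccccc3)cc(OCc3ccccc3)c([C@H]3c4c(OCc5ccccc5)cc(OCc5ccccc5)cc4O[C@H](c4ccc(OCc5ccccc5)c(OCc5ccccc5)c4)[C@@H]3OC(=O)c3cc(OCc4ccccc4)c(OCc4ccccc4)c(OCc4ccccc4)c3)c2O[C@@H]1c1cc(OCc2ccccc2)c(OCc2ccccc2)c(OCc2ccccc2)c1)c1cc(OCc2ccccc2)c(OCc2ccccc2)c(OCc2ccccc2)c1
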